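## The problem

Compound 25 is a cyclohexene (ring A; carbons r1–r6: r1 carries the propanoate arm, r2 carries ring C, r3 and r4 are CH2, r5 carries the lactone carbonyl, r6 carries the lactol carbon) cis-fused along r5–r6 to a γ-lactone lactol (ring B). The tetrasubstituted r1=r2 bond bears on r1 a methyl propanoate with a stereocentre at its α-carbon (Cα), and on r2 a 1,3,3-trimethylcyclohexyl group (ring C) attached through a quaternary stereocentre (Cq). Of the five stereocentres, r5 and r6 are adjacent and cis and can be made together, and the lactol carbon is a hemiacetal that follows r6 through ring–chain tautomerism. Cα lies one bond outside ring A and can be steered by r6 only while it is held in a ring. Cq is insulated from the others by the flat r1=r2 unit, so ring A and Cq each need their own reagent control. Every bond made at r1 or r2 sits next to a tert-alkyl group. Ring B is a masked cis aldehyde–acid: base opens it to an aldehyde whose α-hydrogen (on r6) is also allylic, so epimerisation at r6 and migration of the double bond threaten, and Cα–H (α to the ester, allylic) is similarly labile. The feature that opens the key step is that the ester carbonyl carbon lies four atoms (Cα, r1, r6, lactol carbon) from the lactol oxygen, which is cis to r1. That carbonyl can therefore be one carbon monoxide inserted between a vinyl-derived Cα and that oxygen, closing a six-membered lactone (ring D) in which allylic strain against ring C fixes Cα.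

## Retrosynthesis

25 ⇒ 24. The methyl ester C–O bond is cut and the acyl carbon is rejoined to the lactol oxygen, giving the tricyclic bis-lactone 24. This is preferred to carrying an open ester because 24 holds Cα in ring D and hides both the lactol hydroxyl and the ester in one acylal. The forward reaction must be a methanolysis that opens only the six-membered acylal lactone and leaves ring B to reclose.

24 ⇒ 22 + 23 (key disconnection). The Cα–C(acyl) bond and the acyl–O bond are cut, leaving the r1-vinyl diene lactol 22 and carbon monoxide 23. The neighbouring cut, Cα–r1 (coupling a propanoate enolate with triflate 17), makes the same skeleton but gives no control at Cα and closes no ring; it is kept as the fallback. Cutting through CO removes a stereocentre, a ring and a carbonyl at once, so 22 has only ring-fusion stereocentres. The forward reaction must add hydride to the vinyl CH2, insert CO at Cα and not at r2, and let the lactol hydroxyl capture the acyl group.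

22 ⇒ 21 ⇒ 20 ⇒ 19. Ring B is opened at the lactone C–O bond to the cis aldehyde–ester 21, which comes from alcohol 20 and silyl ether 19. The aldehyde oxidation level is introduced last because a free or masked aldehyde would not survive the hydride and base used earlier. The forward steps must avoid base once the aldehyde exists.

19 ⇒ 17 + 18, 17 ⇒ 15, 15 ⇒ 13. The r1–vinyl bond is cut to enol triflate 17 and vinylboronate 18. Triflate 17 is traced to enone 15, because conjugate hydride addition gives the r1–r2 enolate regiospecifically; a saturated r1 ketone could not distinguish r2 from r6. Enone 15 is traced to alkene 13 by an ene reaction with singlet oxygen, which moves the double bond from r1=r2 to r2=r3 while oxygenating r1. The forward ene reaction must abstract hydrogen from r3 and not from r6.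

13 ⇒ 12 ⇒ 10 + 11. The r5–r6 and r3–r4 bonds are cut (Diels–Alder), giving diene 10 and the acryloyl oxazolidinone 11. A cycloaddition with a butenolide dienophile across r5–r6 would deliver ring B directly, but it would leave the alkene at r2=r3 with r1 unoxidised and would depend on weak regiocontrol by one alkyl group. Here the silyloxymethyl terminus ("ortho") and the tert-alkyl group ("para") direct in the same sense, the endo mode gives the cis r5/r6 pair, and the auxiliary sets the absolute configuration without reference to Cq. The ring A stereocentres are thus added to a fragment that already carries Cq.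

10 ⇒ 8 + 9, 8 ⇒ 6 ⇒ 5 ⇒ 4 ⇒ 3 ⇒ 1 + 2. The diene is cut at its central C–C bond to enol triflate 8 and boronate 9. Triflate 8 comes from methyl ketone 6, and 6 from acid 5. Acid 5 is the oxidative remnant of the phenyl group in 4, whose gem-dimethyl carbon was the carbonyl of ketone 3. Ketone 3 arises by enantioselective conjugate addition of phenylboronic acid 2 to enone 1, which creates Cq. Phenyl is chosen as the carboxyl precursor because, unlike an alkenyl group, it is not expected to trap the tertiary cation of the gem-dimethylation. The ketone ends up 1,3 to Cq, exactly where the gem-dimethyl group is needed.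

## Roads not taken

Alternative 1: The cut is through ring B at r5–C(carbonyl) and r6–C(acetal). In the forward direction benzyloxyketene A2, generated in situ with an amine base, would add across r5=r6 of the ring A diene ester A1 to give the cis-fused cyclobutanone A3. Baeyer–Villiger oxygen insertion next to the alkoxy-bearing carbon and debenzylation would then lead to 25. Merits: the two ring B carbons, the cis fusion and the right oxidation pattern arrive in two operations; ketene polarisation secures the regiochemistry; no pressurised carbon monoxide and no free aldehyde are needed. On ring B alone this road is shorter than the chosen one. Weak points: the only stereocentres near the reacting alkene are Cα, which is exocyclic and freely rotating, and the remote Cq, so the face of addition, and with it r5 and r6, is poorly controlled. A1 has a Cα–H that is α to an ester and allylic to a conjugated diene, and it must survive the amine base. Cα would have to be set on an acyclic arm. The peracid meets an electron-rich tetrasubstituted alkene, and hydrogenolytic debenzylation meets the same alkene. The chosen plan sets r5 and r6 by an auxiliary before any labile centre exists and sets Cα inside ring D, at the price of more steps on ring B.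

Alternative 2: The cut is in ring C, at the bond from Cq to the ring methylene remote from the future gem-dimethyl carbon. In the forward direction a chiral phosphoric acid would protonate the methylene of dienyl cyclopentanol A4, and migration of a cyclopentane bond to the allyl cation would give the 2-alkenyl-2-methylcyclohexanone A5. Merits: ring C and Cq are formed together in one catalytic, metal-free, enantioselective step on a ring A fragment taken from the chiral pool, and no cationic gem-dimethylation of a ketone is needed. Weak points: the ketone lands next to Cq, so the gem-dimethyl group needs double α′-methylation followed by removal of a carbonyl flanked by two quaternary carbons, which costs several steps. A4 carries a ketal and a silyl ether under a strong Brønsted acid, and the catalyst must override the existing r5 centre. The r6 carbon, the vinyl group and ring B would all still have to be added afterwards to a late intermediate, with the cis r5/r6 relationship unsolved. The chosen plan is equally catalytic at Cq, puts the carbonyl where one step turns it into the gem-dimethyl group, and builds r5/r6 in a single controlled cycloaddition.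

Alternative 3: The cut removes three ring A bonds (r1–r6, r2–r3, r4–r5). In the forward direction the enyne ester A6 (alkyne = r1 and r2, butenolide alkene = r5 and r6) and acetylene A7 would combine under a cationic rhodium bisphosphine catalyst to give the tricyclic diene bis-lactone A8. Hydrogenation of its disubstituted r3=r4 bond would give 24. Merits: this is by far the most convergent road; ring A and ring D form in one step from three components, and the count to 24 could be about half that of the chosen plan. Weak points: A6 carries a propargylic Cα–H on an activated acylal ester that is prone to epimerisation and allene formation, and its acylal carbon is itself configurationally mobile. The tert-alkyl alkyne must enter a crowded metallacycle while acetylene can trimerise by itself. The final hydrogenation must spare r1=r2 and the acylal. The chosen plan gives up that brevity for stereocentres each set by a separate, well-precedented event and for intermediates without a labile propargylic centre.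

Key step: step 15

Assumption: the lactol carbon is configurationally mobile (ring–chain tautomerism), so 22 and 25 are drawn as the anomer with the hydroxyl cis to r1; this is the anomer the key step consumes and is taken to be the preferred form of 25 (hydrogen bond to the ester carbonyl).

## Route

Step 1
Reactants: 1 3-methylcyclohex-2-en-1-one; 2 phenylboronic acid
Product: 3 (3S)-3-methyl-3-phenylcyclohexan-1-one
Conditions: Pd(OCOCF3)2 (5 mol%), (R)-t-BuPyOx (6 mol%), NH4PF6, H2O, ClCH2CH2Cl, 40 °C
Reagents that add atoms: none
Why: Palladium-catalysed enantioselective conjugate addition of an arylboronic acid to a β-substituted cyclic enone with a pyridine–oxazoline ligand; the (R)-ligand is chosen to deliver phenyl to the face that gives the (S) quaternary centre, which becomes Cq.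

Step 2
Reactants: 3 (3S)-3-methyl-3-phenylcyclohexan-1-one
Product: 4 [(1S)-1,3,3-trimethylcyclohexyl]benzene
Conditions: Me2TiCl2 (from Me2Zn, TiCl4), CH2Cl2, −30 °C to rt
Reagents that add atoms: dimethyltitanium dichloride, C[Ti](C)(Cl)Cl
Why: Geminal dimethylation of a ketone with Me2TiCl2 (methyl addition, ionisation of the titanium alkoxide, second methyl transfer); Cq is not involved and the unactivated phenyl ring is a poor trap for the tertiary cation.

Step 3
Reactants: 4 [(1S)-1,3,3-trimethylcyclohexyl]benzene
Product: 5 (1S)-1,3,3-trimethylcyclohexane-1-carboxylic acid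
Conditions: RuCl3·xH2O (cat.), NaIO4, EtOAc/MeCN/H2O, rt
Reagents that add atoms: sodium periodate, [Na+].[O-]I(=O)(=O)=O; water, O
Why: RuO4 generated catalytically degrades a phenyl ring to a carboxylic acid with the ipso carbon retained; the hydrocarbon has no other oxidisable site and Cq is untouched.

Step 4
Reactants: 5 (1S)-1,3,3-trimethylcyclohexane-1-carboxylic acid
Product: 6 1-[(1S)-1,3,3-trimethylcyclohexyl]ethan-1-one
Conditions: MeLi (2.5 equiv), Et2O, 0 °C to rt; aq. NH4Cl
Reagents that add atoms: methyllithium, [Li]C
Why: Addition of methyllithium to the lithium carboxylate gives a geminal dialkoxide that releases the methyl ketone only on work-up; the neopentyl-type carboxylate resists over-addition.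

Step 5
Reactants: 6 1-[(1S)-1,3,3-trimethylcyclohexyl]ethan-1-one
Product: 8 1-[(1S)-1,3,3-trimethylcyclohexyl]ethenyl trifluoromethanesulfonate, via potassium enolate 7 (not isolated)
Conditions: KN(SiMe3)2, THF, −78 °C; then PhNTf2, −78 °C to 0 °C
Reagents that add atoms: N-phenylbis(trifluoromethanesulfonimide), O=S(=O)(N(c1ccccc1)S(=O)(=O)C(F)(F)F)C(F)(F)F
Why: Only one enolate can form because the other α-carbon is quaternary; O-sulfonylation gives the 1-(tert-alkyl)vinyl triflate.

Step 6
Reactants: 8 1-[(1S)-1,3,3-trimethylcyclohexyl]ethenyl trifluoromethanesulfonate; 9 (E)-tert-butyldimethyl{[3-(4,4,5,5-tetramethyl-1,3,2-dioxaborolan-2-yl)prop-2-en-1-yl]oxy}silane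
Product: 10 tert-butyldimethyl{[(2E)-4-[(1S)-1,3,3-trimethylcyclohexyl]penta-2,4-dien-1-yl]oxy}silane
Conditions: Pd(PPh3)4 (5 mol%), aq. K3PO4, 1,4-dioxane, 60 °C
Reagents that add atoms: none
Why: Suzuki–Miyaura coupling of an alkenyl triflate with an (E)-alkenylboronate proceeds with retention of geometry and gives the (E)-1,3-disubstituted diene.

Step 7
Reactants: 10 tert-butyldimethyl{[(2E)-4-[(1S)-1,3,3-trimethylcyclohexyl]penta-2,4-dien-1-yl]oxy}silane; 11 (4S)-3-acryloyl-4-benzyl-1,3-oxazolidin-2-one
Product: 12 (4S)-4-benzyl-3-{[(1R,2S)-2-{[(tert-butyldimethylsilyl)oxy]methyl}-4-[(1S)-1,3,3-trimethylcyclohexyl]cyclohex-3-en-1-yl]carbonyl}-1,3-oxazolidin-2-one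
Conditions: 11 (1.5 equiv), Et2AlCl (2.0 equiv), CH2Cl2, −78 °C
Reagents that add atoms: none
Why: Auxiliary-controlled Diels–Alder reaction of the aluminium-chelated s-cis acryloyl imide; the diene adds to the face away from the benzyl group, which sets (R) at r5, and the endo mode with the (E)-diene sets r6 cis to it. The silyloxymethyl terminus ("ortho") and the tert-alkyl group ("para") direct the regiochemistry in the same sense and place the new alkene at r1=r2.

Step 8
Reactants: 12 (4S)-4-benzyl-3-{[(1R,2S)-2-{[(tert-butyldimethylsilyl)oxy]methyl}-4-[(1S)-1,3,3-trimethylcyclohexyl]cyclohex-3-en-1-yl]carbonyl}-1,3-oxazolidin-2-one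
Product: 13 methyl (1R,2S)-2-{[(tert-butyldimethylsilyl)oxy]methyl}-4-[(1S)-1,3,3-trimethylcyclohexyl]cyclohex-3-ene-1-carboxylate
Conditions: MeOMgBr (from MeMgBr, MeOH), CH2Cl2/MeOH, 0 °C
Reagents that add atoms: methanol, CO
Why: Transesterification of an N-acyl oxazolidinone at the exocyclic carbonyl with methoxymagnesium bromide is mild enough not to epimerise r5, and the auxiliary is recovered.

Step 9
Reactants: 13 methyl (1R,2S)-2-{[(tert-butyldimethylsilyl)oxy]methyl}-4-[(1S)-1,3,3-trimethylcyclohexyl]cyclohex-3-ene-1-carboxylate
Product: 15 methyl (1R,2S)-2-{[(tert-butyldimethylsilyl)oxy]methyl}-3-oxo-4-[(1S)-1,3,3-trimethylcyclohexyl]cyclohex-4-ene-1-carboxylate, via allylic hydroperoxide 14 (not isolated)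
Conditions: O2, tetraphenylporphyrin (cat.), hν, CH2Cl2, 0 °C; then Ac2O, pyridine, DMAP (cat.), 0 °C to rt
Reagents that add atoms: oxygen, O=O
Why: Schenck ene reaction: singlet oxygen should abstract an r3 hydrogen (geminal to the bulky tert-alkyl group) and bond to the unhindered r1, moving the alkene to r2=r3. Acetylation and elimination of the secondary hydroperoxide (Kornblum–DeLaMare-type dehydration) then gives the enone, so the configuration of the hydroperoxide carbon does not matter.

Step 10
Reactants: 15 methyl (1R,2S)-2-{[(tert-butyldimethylsilyl)oxy]methyl}-3-oxo-4-[(1S)-1,3,3-trimethylcyclohexyl]cyclohex-4-ene-1-carboxylate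
Product: 17 methyl (1R,2S)-2-{[(tert-butyldimethylsilyl)oxy]methyl}-3-{[(trifluoromethyl)sulfonyl]oxy}-4-[(1S)-1,3,3-trimethylcyclohexyl]cyclohex-3-ene-1-carboxylate, via lithium enolate 16 (not isolated)
Conditions: LiBH(s-Bu)3 (1.1 equiv), THF, −78 °C; then PhNTf2, −78 °C to rt
Reagents that add atoms: N-phenylbis(trifluoromethanesulfonimide), O=S(=O)(N(c1ccccc1)S(=O)(=O)C(F)(F)F)C(F)(F)F
Why: Conjugate reduction of the β-unsubstituted, carbonyl-hindered enone gives the r1–r2 enolate regiospecifically, and O-triflation without equilibration fixes the tetrasubstituted enol triflate. No enolate forms towards r6, so its configuration is kept.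

Step 11
Reactants: 17 methyl (1R,2S)-2-{[(tert-butyldimethylsilyl)oxy]methyl}-3-{[(trifluoromethyl)sulfonyl]oxy}-4-[(1S)-1,3,3-trimethylcyclohexyl]cyclohex-3-ene-1-carboxylate; 18 4,4,5,5-tetramethyl-2-vinyl-1,3,2-dioxaborolane
Product: 19 methyl (1R,2R)-2-{[(tert-butyldimethylsilyl)oxy]methyl}-3-ethenyl-4-[(1S)-1,3,3-trimethylcyclohexyl]cyclohex-3-ene-1-carboxylate
Conditions: Pd(dppf)Cl2 (5 mol%), K3PO4, 1,4-dioxane/H2O, 60 °C
Reagents that add atoms: none
Why: Suzuki–Miyaura coupling of an alkenyl triflate; the small vinyl partner should be tolerated next to the tert-alkyl group, and the weak base leaves the cis ester alone.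

Step 12
Reactants: 19 methyl (1R,2R)-2-{[(tert-butyldimethylsilyl)oxy]methyl}-3-ethenyl-4-[(1S)-1,3,3-trimethylcyclohexyl]cyclohex-3-ene-1-carboxylate
Product: 20 methyl (1R,2R)-3-ethenyl-2-(hydroxymethyl)-4-[(1S)-1,3,3-trimethylcyclohexyl]cyclohex-3-ene-1-carboxylate
Conditions: HF·pyridine, pyridine, THF, 0 °C
Reagents that add atoms: none
Why: Buffered fluoride desilylation avoids the alkoxide that would attack the cis ester; the alcohol is carried on crude.

Step 13
Reactants: 20 methyl (1R,2R)-3-ethenyl-2-(hydroxymethyl)-4-[(1S)-1,3,3-trimethylcyclohexyl]cyclohex-3-ene-1-carboxylate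
Product: 21 methyl (1R,2R)-3-ethenyl-2-formyl-4-[(1S)-1,3,3-trimethylcyclohexyl]cyclohex-3-ene-1-carboxylate
Conditions: Dess–Martin periodinane, pyridine, CH2Cl2, 0 °C
Reagents that add atoms: none
Why: Dess–Martin oxidation under buffered, non-basic conditions should give the β,γ-unsaturated aldehyde without epimerisation at r6 or alkene migration.

Step 14
Reactants: 21 methyl (1R,2R)-3-ethenyl-2-formyl-4-[(1S)-1,3,3-trimethylcyclohexyl]cyclohex-3-ene-1-carboxylate
Product: 22 (3R,3aR,7aR)-4-ethenyl-3-hydroxy-5-[(1S)-1,3,3-trimethylcyclohexyl]-3a,6,7,7a-tetrahydro-2-benzofuran-1(3H)-one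
Conditions: 1 M HCl (aq.)/THF, rt to 40 °C
Reagents that add atoms: water, O
Why: Acid-catalysed hydration of the aldehyde and acyl transfer from the cis ester to the hydrate (the way cis-2-formyl carboxylic esters give pseudo-acids) expels methanol and closes ring B. The lactol carbon settles by ring–chain tautomerism, and the aldehyde never meets base.

Step 15
Reactants: 22 (3R,3aR,7aR)-4-ethenyl-3-hydroxy-5-[(1S)-1,3,3-trimethylcyclohexyl]-3a,6,7,7a-tetrahydro-2-benzofuran-1(3H)-one; 23 carbon monoxide
Product: 24 tricyclic bis-lactone: the lactol oxygen of 22 is acylated by a (2R)-propanoyl bridge from r1, so that the δ-lactone (ring D) and the γ-lactone (ring B) share the acetal carbon, with the Cα methyl on the face of r6–H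
Conditions: Pd(OAc)2 (5 mol%), Xantphos (6 mol%), TsOH·H2O (10 mol%), CO (30 bar), toluene, 80 °C
Reagents that add atoms: none
Why: Proposed new method: a palladium hydride (zerovalent palladium protonated by the sulfonic acid) should add to the unhindered CH2 terminus of the diene to give an allylpalladium over Cα, r1 and r2, carbon monoxide should insert at Cα, and the acylpalladium should be captured by the lactol hydroxyl; the closest known reaction types are palladium-catalysed hydroalkoxycarbonylation of 1,3-dienes to β,γ-unsaturated esters and cyclocarbonylation of unsaturated alcohols to lactones, whereas capture by a hemiacetal hydroxyl on a tetrasubstituted diene is not documented. Ring D closes by C–O bond formation, the lactol oxygen attacking the acyl carbon (6-exo-trig), which leaves r1=r2 in place. At Cα the hydrogen must lie in the alkene plane facing ring C to avoid allylic 1,3-strain with the tert-alkyl group, and ring D can close only on the lactol face of that plane, so the methyl group is forced onto the r6–H (convex) face, which is (R). Hydride addition and CO insertion are reversible, so an allylpalladium on the other face can revert and re-enter, and the same arrangement is expected to be the thermodynamically preferred epimer. At the acetal carbon only the anomer with the hydroxyl cis to r1 can reach the acyl group; tautomerism of 22 supplies it and acylation fixes it. The step needs regioselective hydride addition to the terminal carbon and acyl delivery at Cα, not r2, which the full substitution of r2 and its ring C substituent secure. It also needs lactonisation to outrun β-hydride elimination, which CO pressure and the proximity of the hydroxyl favour. An achiral wide-bite-angle bisphosphine is used because the substrate, not the ligand, decides Cα.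

Step 16
Reactants: 24 tricyclic bis-lactone
Product: 25 methyl (2R)-2-[(3R,3aR,7aR)-3-hydroxy-1-oxo-5-[(1S)-1,3,3-trimethylcyclohexyl]-1,3,3a,6,7,7a-hexahydro-2-benzofuran-4-yl]propanoate
Conditions: K2CO3 (1 equiv), MeOH, −10 to 0 °C; then pH 4 buffer
Reagents that add atoms: methanol, CO
Why: Methoxide should open the six-membered acylal lactone, which is more electrophilic than the five-membered one, at its carbonyl carbon; the hydroxy lactone is the leaving group and recloses on acidification. Cα is not involved, and cold, brief treatment limits exposure of the transient aldehyde–carboxylate.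

## Compound list

1 | 3-methylcyclohex-2-en-1-one | CC1=CC(=O)CCC1 | starting material
2 | phenylboronic acid | OB(O)c1ccccc1 | starting material
3 | (3S)-3-methyl-3-phenylcyclohexan-1-one | c1ccccc1[C@@]2(C)CCCC(=O)C2 | intermediate
4 | [(1S)-1,3,3-trimethylcyclohexyl]benzene | c1ccccc1[C@@]2(C)CCCC(C)(C)C2 | intermediate
5 | (1S)-1,3,3-trimethylcyclohexane-1-carboxylic acid | OC(=O)[C@@]1(C)CCCC(C)(C)C1 | intermediate
6 | 1-[(1S)-1,3,3-trimethylcyclohexyl]ethan-1-one | CC(=O)[C@@]1(C)CCCC(C)(C)C1 | intermediate
7 | potassium 1-[(1S)-1,3,3-trimethylcyclohexyl]ethen-1-olate | [K]OC(=C)[C@@]1(C)CCCC(C)(C)C1 | intermediate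
8 | 1-[(1S)-1,3,3-trimethylcyclohexyl]ethenyl trifluoromethanesulfonate | C=C(OS(=O)(=O)C(F)(F)F)[C@@]1(C)CCCC(C)(C)C1 | intermediate
9 | (E)-tert-butyldimethyl{[3-(4,4,5,5-tetramethyl-1,3,2-dioxaborolan-2-yl)prop-2-en-1-yl]oxy}silane | CC(C)(C)[Si](C)(C)OC/C=C/B1OC(C)(C)C(C)(C)O1 | starting material
10 | tert-butyldimethyl{[(2E)-4-[(1S)-1,3,3-trimethylcyclohexyl]penta-2,4-dien-1-yl]oxy}silane | C=C(/C=C/CO[Si](C)(C)C(C)(C)C)[C@@]1(C)CCCC(C)(C)C1 | intermediate
11 | (4S)-3-acryloyl-4-benzyl-1,3-oxazolidin-2-one | C=CC(=O)N1[C@@H](Cc2ccccc2)COC1=O | starting material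
12 | (4S)-4-benzyl-3-{[(1R,2S)-2-{[(tert-butyldimethylsilyl)oxy]methyl}-4-[(1S)-1,3,3-trimethylcyclohexyl]cyclohex-3-en-1-yl]carbonyl}-1,3-oxazolidin-2-one | C1=C([C@@]2(C)CCCC(C)(C)C2)CC[C@@H](C(=O)N3[C@@H](Cc4ccccc4)COC3=O)[C@H]1CO[Si](C)(C)C(C)(C)C | intermediate
13 | methyl (1R,2S)-2-{[(tert-butyldimethylsilyl)oxy]methyl}-4-[(1S)-1,3,3-trimethylcyclohexyl]cyclohex-3-ene-1-carboxylate | C1=C([C@@]2(C)CCCC(C)(C)C2)CC[C@@H](C(=O)OC)[C@H]1CO[Si](C)(C)C(C)(C)C | intermediate
14 | methyl (1R,2S,3S)-2-{[(tert-butyldimethylsilyl)oxy]methyl}-3-hydroperoxy-4-[(1S)-1,3,3-trimethylcyclohexyl]cyclohex-4-ene-1-carboxylate (hydroperoxide trans to the silyloxymethyl group expected) | OO[C@@H]1C([C@@]2(C)CCCC(C)(C)C2)=CC[C@@H](C(=O)OC)[C@H]1CO[Si](C)(C)C(C)(C)C | intermediate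
15 | methyl (1R,2S)-2-{[(tert-butyldimethylsilyl)oxy]methyl}-3-oxo-4-[(1S)-1,3,3-trimethylcyclohexyl]cyclohex-4-ene-1-carboxylate | O=C1C([C@@]2(C)CCCC(C)(C)C2)=CC[C@@H](C(=O)OC)[C@H]1CO[Si](C)(C)C(C)(C)C | intermediate
16 | lithium enolate of 15 after conjugate reduction (r1–r2 enolate) | [Li]OC1=C([C@@]2(C)CCCC(C)(C)C2)CC[C@@H](C(=O)OC)[C@H]1CO[Si](C)(C)C(C)(C)C | intermediate
17 | methyl (1R,2S)-2-{[(tert-butyldimethylsilyl)oxy]methyl}-3-{[(trifluoromethyl)sulfonyl]oxy}-4-[(1S)-1,3,3-trimethylcyclohexyl]cyclohex-3-ene-1-carboxylate | O=S(=O)(OC1=C([C@@]2(C)CCCC(C)(C)C2)CC[C@@H](C(=O)OC)[C@H]1CO[Si](C)(C)C(C)(C)C)C(F)(F)F | intermediate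
18 | 4,4,5,5-tetramethyl-2-vinyl-1,3,2-dioxaborolane | C=CB1OC(C)(C)C(C)(C)O1 | starting material
19 | methyl (1R,2R)-2-{[(tert-butyldimethylsilyl)oxy]methyl}-3-ethenyl-4-[(1S)-1,3,3-trimethylcyclohexyl]cyclohex-3-ene-1-carboxylate | C=CC1=C([C@@]2(C)CCCC(C)(C)C2)CC[C@@H](C(=O)OC)[C@H]1CO[Si](C)(C)C(C)(C)C | intermediate
20 | methyl (1R,2R)-3-ethenyl-2-(hydroxymethyl)-4-[(1S)-1,3,3-trimethylcyclohexyl]cyclohex-3-ene-1-carboxylate | C=CC1=C([C@@]2(C)CCCC(C)(C)C2)CC[C@@H](C(=O)OC)[C@H]1CO | intermediate
21 | methyl (1R,2R)-3-ethenyl-2-formyl-4-[(1S)-1,3,3-trimethylcyclohexyl]cyclohex-3-ene-1-carboxylate | C=CC1=C([C@@]2(C)CCCC(C)(C)C2)CC[C@@H](C(=O)OC)[C@H]1C=O | intermediate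
22 | (3R,3aR,7aR)-4-ethenyl-3-hydroxy-5-[(1S)-1,3,3-trimethylcyclohexyl]-3a,6,7,7a-tetrahydro-2-benzofuran-1(3H)-one | C=CC1=C([C@@]2(C)CCCC(C)(C)C2)CC[C@H]2C(=O)O[C@@H](O)[C@@H]12 | intermediate
23 | carbon monoxide | [C-]#[O+] | starting material
24 | tricyclic bis-lactone (δ-lactone and γ-lactone sharing the acetal carbon; Cα (R), methyl on the r6–H face; ring B cis-fused; Cq (S)) | C[C@H]1C(=O)O[C@@H]2OC(=O)[C@@H]3CCC(=C1[C@H]23)[C@@]4(C)CCCC(C)(C)C4 | intermediate
25 | methyl (2R)-2-[(3R,3aR,7aR)-3-hydroxy-1-oxo-5-[(1S)-1,3,3-trimethylcyclohexyl]-1,3,3a,6,7,7a-hexahydro-2-benzofuran-4-yl]propanoate | COC(=O)[C@H](C)C1=C([C@@]2(C)CCCC(C)(C)C2)CC[C@H]2C(=O)O[C@@H](O)[C@@H]12 | target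

## Step count and weak points

Total: 16 steps. Longest linear sequence: 16 steps (1 to 25); 2, 9, 11, 18 and 23 are bought.

Step 15 (key step, new method). Most likely failure: no productive turnover, because the crowded tetrasubstituted diene does not accept the hydride or because the weakly nucleophilic hemiacetal hydroxyl captures the acylpalladium too slowly, so that β-hydride elimination returns the diene; incomplete control at Cα is the second risk. Fallback by known chemistry, setting out from 17 and returning at 24: Negishi coupling of triflate 17 with the Reformatsky reagent of tert-butyl 2-bromopropanoate (Pd(PPh3)4, THF) should give the tert-butyl propanoate F1 as both Cα epimers. HF·pyridine then gives the alcohol F2, and Dess–Martin oxidation gives the aldehyde F3. Aqueous trifluoroacetic acid removes the tert-butyl ester and closes ring B to the lactol acid F4. Carbodiimide lactonisation (EDC, DMAP) of the lactol hydroxyl onto the acid gives 24 together with its Cα epimer F5. DBU in toluene should equilibrate F5 to 24, in which the methyl group avoids ring C and sits on the convex face.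

Step 9. Most likely failure: wrong regiochemistry of the ene reaction (abstraction of the r6 hydrogen with oxygen delivered to r2), or loss of the silyloxy group by β-elimination once the ketone is formed in the presence of amine. Fallback, setting out from 13 and returning at 15: allylic oxidation at the unhindered r3 methylene (CrO3, 3,5-dimethylpyrazole) gives the transposed enone F6. Nucleophilic epoxidation (t-BuOOH, DBU) gives the epoxy ketone F7. Wharton transposition (N2H4·H2O, AcOH) gives the allylic alcohol F8 with oxygen on r1 and the alkene at r2=r3. Dess–Martin oxidation then gives 15.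

Step 12. Most likely failure: premature lactonisation of the cis γ-hydroxy ester by acyl transfer to the free hydroxyl, which removes the ester that step 14 needs. Fallback, setting out from 19 and returning at 22: Bu4NF in THF is used to drive that lactonisation to completion, giving the cis-fused lactone F9. Bu4NOH (1 equiv) opens it to the hydroxy acid F10, kept as its tetrabutylammonium salt so that it cannot reclose. Dess–Martin oxidation in the presence of pyridine and acidification then give 22 directly, which also bypasses the acid treatment of a free aldehyde in step 14.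

Step 16. Most likely failure: epimerisation at r6 or migration of the ring double bond into conjugation while the ring-opened aldehyde–carboxylate is exposed to base, or competing attack on the ring B carbonyl. Fallback, setting out from 24 and returning at 25: HCl in methanol (from acetyl chloride) transesterifies the acylal under acid and keeps the aldehyde masked as the methyl pseudo-ester F11. Dilute aqueous HCl in THF then hydrolyses the methyl acetal back to the lactol, in the manner of step 14, to give 25.

## Further compounds

F1 | step 15 | methyl (1R,2R)-2-{[(tert-butyldimethylsilyl)oxy]methyl}-3-[1-(tert-butoxy)-1-oxopropan-2-yl]-4-[(1S)-1,3,3-trimethylcyclohexyl]cyclohex-3-ene-1-carboxylate (both Cα epimers) | CC(C(=O)OC(C)(C)C)C1=C([C@@]2(C)CCCC(C)(C)C2)CC[C@@H](C(=O)OC)[C@H]1CO[Si](C)(C)C(C)(C)C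
F2 | step 15 | methyl (1R,2R)-3-[1-(tert-butoxy)-1-oxopropan-2-yl]-2-(hydroxymethyl)-4-[(1S)-1,3,3-trimethylcyclohexyl]cyclohex-3-ene-1-carboxylate (both Cα epimers) | CC(C(=O)OC(C)(C)C)C1=C([C@@]2(C)CCCC(C)(C)C2)CC[C@@H](C(=O)OC)[C@H]1CO
F3 | step 15 | methyl (1R,2R)-3-[1-(tert-butoxy)-1-oxopropan-2-yl]-2-formyl-4-[(1S)-1,3,3-trimethylcyclohexyl]cyclohex-3-ene-1-carboxylate (both Cα epimers) | CC(C(=O)OC(C)(C)C)C1=C([C@@]2(C)CCCC(C)(C)C2)CC[C@@H](C(=O)OC)[C@H]1C=O
F4 | step 15 | 2-[(3R,3aR,7aR)-3-hydroxy-1-oxo-5-[(1S)-1,3,3-trimethylcyclohexyl]-1,3,3a,6,7,7a-hexahydro-2-benzofuran-4-yl]propanoic acid (both Cα epimers) | CC(C(O)=O)C1=C([C@@]2(C)CCCC(C)(C)C2)CC[C@H]2C(=O)O[C@@H](O)[C@@H]12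
F5 | step 15 | Cα epimer of bis-lactone 24 (methyl on the ring B face) | C[C@@H]1C(=O)O[C@@H]2OC(=O)[C@@H]3CCC(=C1[C@H]23)[C@@]4(C)CCCC(C)(C)C4
F6 | step 9 | methyl (1R,2S)-2-{[(tert-butyldimethylsilyl)oxy]methyl}-5-oxo-4-[(1S)-1,3,3-trimethylcyclohexyl]cyclohex-3-ene-1-carboxylate | C1=C([C@@]2(C)CCCC(C)(C)C2)C(=O)C[C@@H](C(=O)OC)[C@H]1CO[Si](C)(C)C(C)(C)C
F7 | step 9 | 3,4-epoxide of F6 (either epoxide face) | C12OC1([C@@]3(C)CCCC(C)(C)C3)C(=O)C[C@@H](C(=O)OC)[C@H]2CO[Si](C)(C)C(C)(C)C
F8 | step 9 | methyl (1R,2S)-2-{[(tert-butyldimethylsilyl)oxy]methyl}-3-hydroxy-4-[(1S)-1,3,3-trimethylcyclohexyl]cyclohex-4-ene-1-carboxylate (either carbinol epimer) | OC1C([C@@]2(C)CCCC(C)(C)C2)=CC[C@@H](C(=O)OC)[C@H]1CO[Si](C)(C)C(C)(C)C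
F9 | step 12 | (3aR,7aR)-4-ethenyl-5-[(1S)-1,3,3-trimethylcyclohexyl]-3a,6,7,7a-tetrahydro-2-benzofuran-1(3H)-one | C=CC1=C([C@@]2(C)CCCC(C)(C)C2)CC[C@H]2C(=O)OC[C@@H]12
F10 | step 12 | (1R,2R)-3-ethenyl-2-(hydroxymethyl)-4-[(1S)-1,3,3-trimethylcyclohexyl]cyclohex-3-ene-1-carboxylic acid | C=CC1=C([C@@]2(C)CCCC(C)(C)C2)CC[C@@H](C(=O)O)[C@H]1CO
F11 | step 16 | methyl (2R)-2-[(3R,3aR,7aR)-3-methoxy-1-oxo-5-[(1S)-1,3,3-trimethylcyclohexyl]-1,3,3a,6,7,7a-hexahydro-2-benzofuran-4-yl]propanoate (anomer as drawn; the other may accompany it) | COC(=O)[C@H](C)C1=C([C@@]2(C)CCCC(C)(C)C2)CC[C@H]2C(=O)O[C@@H](OC)[C@@H]12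
A1 | alternative 1 | methyl (2R)-2-{2-[(1S)-1,3,3-trimethylcyclohexyl]cyclohexa-1,5-dien-1-yl}propanoate | COC(=O)[C@H](C)C1=C([C@@]2(C)CCCC(C)(C)C2)CCC=C1
A2 | alternative 1 | benzyloxyketene | O=C=COCc1ccccc1
A3 | alternative 1 | cis-fused benzyloxycyclobutanone (carbonyl on r5, benzyloxy-bearing carbon on r6) | COC(=O)[C@H](C)C1=C([C@@]2(C)CCCC(C)(C)C2)CC[C@H]2C(=O)[C@@H](OCc3ccccc3)[C@@H]12
A4 | alternative 2 | 1-[1-(ring A alkenyl)ethenyl]cyclopentan-1-ol, ring A carrying the ethylene ketal on r1 and the silyloxymethyl group on r5 | OC1(CCCC1)C(=C)C2=CC[C@@H](CO[Si](C)(C)C(C)(C)C)CC23OCCO3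
A5 | alternative 2 | 2-methyl-2-(ring A alkenyl)cyclohexan-1-one with the same ring A ketal and silyloxymethyl group | C[C@@]1(CCCCC1=O)C2=CC[C@@H](CO[Si](C)(C)C(C)(C)C)CC23OCCO3
A6 | alternative 3 | 5-oxo-2,5-dihydrofuran-2-yl (2R)-2-methyl-4-[(1S)-1,3,3-trimethylcyclohexyl]but-3-ynoate | C[C@H](C#C[C@@]1(C)CCCC(C)(C)C1)C(=O)O[C@@H]2OC(=O)C=C2
A7 | alternative 3 | acetylene | C#C
A8 | alternative 3 | tricyclic diene bis-lactone (24 with an additional r3=r4 double bond) | C[C@H]1C(=O)O[C@@H]2OC(=O)[C@@H]3C=CC(=C1[C@H]23)[C@@]4(C)CCCC(C)(C)C4
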